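**Retrosynthetic overview**

- The target is 7-hydroxy-3,5,6,8,4'-pentamethoxyflavone; O7 is carried as a benzyl ether and freed last by hydrogenolysis.
- Ring C (the pyranone) is the only ring that is made: one ortho methyl ether of an open-chain aryl ketone is cleaved, and the freed oxygen (O1) displaces a β-methoxy group at C2.
- Key disconnection C4–C4a: a pentaoxygenated aryllithium is acylated by the Weinreb amide of 2,3-dimethoxy-3-(4-methoxyphenyl)acrylic acid, which supplies C2, C3, C4 and ring B.
- Feature used: ring A bears oxygen on five carbons, and while ring C is open an axis runs through O7–C7 and C4a. The oxygens at C5 and C8a (and at C6 and C8) are therefore pairwise equivalent, and C4a, the only ring A carbon without oxygen, lies between two methoxy groups.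
- Ring order: rings A and B are bought as benzene rings (1,2,4,5-tetramethoxybenzene and 4-methoxybenzoyl chloride); ring C is closed in step 8.

Key step: step 7

Assumption: the enol ether double bond is drawn as Z throughout; the E isomer or a mixture would serve equally, because the geometry is erased in the addition–elimination of step 8.

**Route**

Step 1
Reactants: 1 1,2,4,5-tetramethoxybenzene
Product: 4 2,3,5,6-tetramethoxyphenol, via aryllithium 2 (not isolated), via lithium arylborate 3 (not isolated)
Conditions: n-BuLi, THF, 0 °C to rt; B(OMe)3, −78 °C to rt; AcOH, 30% H2O2, 0 °C to rt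
Reagents that add atoms: hydrogen peroxide, OO
Why: Directed ortho-lithiation at a CH flanked by two methoxy groups, borylation and oxidative 1,2-aryl shift from boron to oxygen is the standard conversion of an arene C–H into a phenol.

Step 2
Reactants: 4 2,3,5,6-tetramethoxyphenol
Product: 5 1-(benzyloxy)-2,3,5,6-tetramethoxybenzene
Conditions: BnBr, K2CO3, DMF, rt, under N2
Reagents that add atoms: benzyl bromide, BrCc1ccccc1
Why: Williamson ether synthesis on a phenoxide, run under inert gas because the electron-rich phenol is easily oxidised.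

Step 3
Reactants: 5 1-(benzyloxy)-2,3,5,6-tetramethoxybenzene
Product: 6 1-(benzyloxy)-4-bromo-2,3,5,6-tetramethoxybenzene
Conditions: NBS, dry MeCN, 0 °C, dark
Reagents that add atoms: N-bromosuccinimide, O=C1CCC(=O)N1Br
Why: Electrophilic aromatic bromination at the single free position of a pentaalkoxybenzene, kept cold and anhydrous so that substitution outruns oxidation to a quinone.

Step 4
Reactants: 7 methyl methoxyacetate; 8 4-methoxybenzoyl chloride
Product: 10 methyl 2-methoxy-3-(4-methoxyphenyl)-3-oxopropanoate (racemic), via lithium enolate 9 (not isolated)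
Conditions: LiN(i-Pr)2 (2.1 equiv, commercial solution), 7 (2.1 equiv), THF, −78 °C; then 8 (1.0 equiv), −78 to 0 °C; sat. aq NH4Cl
Reagents that add atoms: none
Why: C-acylation of a lithium ester enolate by an acid chloride (crossed Claisen-type acylation), with the second equivalent of enolate taking up the acidic proton of the β-keto ester so that it is not acylated twice.

Step 5
Reactants: 10 methyl 2-methoxy-3-(4-methoxyphenyl)-3-oxopropanoate
Product: 11 methyl (Z)-2,3-dimethoxy-3-(4-methoxyphenyl)prop-2-enoate
Conditions: Cs2CO3, Me2SO4, DMF, 0 °C to rt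
Reagents that add atoms: dimethyl sulfate, COS(=O)(=O)OC
Why: O-alkylation of a β-keto ester enolate, favoured by the loosely paired caesium enolate in DMF, the hard electrophile, and the fact that C-methylation would have to build a quaternary carbon bearing three electron-withdrawing groups.

Step 6
Reactants: 11 methyl (Z)-2,3-dimethoxy-3-(4-methoxyphenyl)prop-2-enoate; 12 N,O-dimethylhydroxylamine hydrochloride
Product: 13 (Z)-N,2,3-trimethoxy-3-(4-methoxyphenyl)-N-methylprop-2-enamide
Conditions: AlMe3 (3 equiv), 12 (3 equiv), CH2Cl2, 0 °C to reflux; cold 0.5 M HCl work-up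
Reagents that add atoms: none
Why: Weinreb amidation, in which the aluminium amide formed from AlMe3 and the amine salt attacks the ester carbonyl even of hindered, conjugated esters and leaves the enol ether untouched.

Step 7
Reactants: 6 1-(benzyloxy)-4-bromo-2,3,5,6-tetramethoxybenzene; 13 (Z)-N,2,3-trimethoxy-3-(4-methoxyphenyl)-N-methylprop-2-enamide
Product: 16 (Z)-1-[4-(benzyloxy)-2,3,5,6-tetramethoxyphenyl]-2,3-dimethoxy-3-(4-methoxyphenyl)prop-2-en-1-one, via aryllithium 14 (not isolated), via tetrahedral lithium adduct 15 (not isolated)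
Conditions: 6 (1.2 equiv), n-BuLi (1.15 equiv), THF, −78 °C; then 13 (1.0 equiv), −78 to 0 °C; sat. aq NH4Cl
Reagents that add atoms: none
Why: Bromine–lithium exchange at −78 °C should give aryllithium 14, held by its two flanking methoxy groups, faster than any deprotonation of the benzyl ether; 14 then adds to the amide carbonyl to form the C4–C4a bond. The adduct 15 is a lithium alkoxide chelated by the N-methoxy oxygen and does not collapse until protonation, so the ketone appears only on work-up and cannot take a second aryl group. The closest known reaction type is the Weinreb ketone synthesis with ortho,ortho-dialkoxyaryllithiums. No ring is closed and no lasting stereocentre is made; the carbinol carbon of 15 is racemic and is lost on work-up. The selectivity needed is attack at the carbonyl rather than the β-carbon, which should follow from the β-carbon being fully substituted, deactivated by its own methoxy donor and shielded by the anisyl group, while the α-methoxy and N-methoxy oxygens hold lithium at the carbonyl. The symmetry of 6 means only one aryllithium can form and either ortho methoxy group can later become O1, and the slight deficit of n-BuLi keeps butyl ketone formation out.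

Step 8
Reactants: 16 (Z)-1-[4-(benzyloxy)-2,3,5,6-tetramethoxyphenyl]-2,3-dimethoxy-3-(4-methoxyphenyl)prop-2-en-1-one
Product: 18 7-(benzyloxy)-3,5,6,8-tetramethoxy-2-(4-methoxyphenyl)-4H-chromen-4-one, via iodomagnesium phenoxide 17 (not isolated)
Conditions: MgI2·OEt2 (1.2 equiv), toluene, 60 °C; then 1 M HCl, THF, rt
Reagents that add atoms: none
Why: Magnesium bridges the ketone oxygen and one of the two equivalent ortho methoxy groups so that iodide removes that methyl group by SN2 (chelation-assisted ortho demethylation), and the freed oxygen then adds 6-endo to the β-carbon and expels methanol (oxa-Michael addition–elimination), which the acid treatment completes.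

Step 9
Reactants: 18 7-(benzyloxy)-3,5,6,8-tetramethoxy-2-(4-methoxyphenyl)-4H-chromen-4-one
Product: 19 7-hydroxy-3,5,6,8-tetramethoxy-2-(4-methoxyphenyl)-4H-chromen-4-one
Conditions: H2 (1 atm), Pd/C, EtOAc–MeOH, rt
Reagents that add atoms: none
Why: Hydrogenolysis of an aryl benzyl ether over Pd/C, under which the tetrasubstituted C2=C3 bond of the chromone (a vinylogous ester) is not reduced at balloon pressure.

**Compound list**

1 | 1,2,4,5-tetramethoxybenzene | COc1cc(OC)c(OC)cc1OC | starting material
2 | (2,3,5,6-tetramethoxyphenyl)lithium | [Li]c1c(OC)c(OC)cc(OC)c1OC | intermediate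
3 | lithium trimethoxy(2,3,5,6-tetramethoxyphenyl)borate | [Li+].CO[B-](OC)(OC)c1c(OC)c(OC)cc(OC)c1OC | intermediate
4 | 2,3,5,6-tetramethoxyphenol | Oc1c(OC)c(OC)cc(OC)c1OC | intermediate
5 | 1-(benzyloxy)-2,3,5,6-tetramethoxybenzene | COc1cc(OC)c(OC)c(OCc2ccccc2)c1OC | intermediate
6 | 1-(benzyloxy)-4-bromo-2,3,5,6-tetramethoxybenzene | COc1c(Br)c(OC)c(OC)c(OCc2ccccc2)c1OC | intermediate
7 | methyl methoxyacetate | COCC(=O)OC | starting material
8 | 4-methoxybenzoyl chloride | COc1ccc(cc1)C(Cl)=O | starting material
9 | lithium (E)-1,2-dimethoxyethenolate (chelated geometry presumed, of no consequence) | CO/C=C(\O[Li])OC | intermediate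
10 | methyl 2-methoxy-3-(4-methoxyphenyl)-3-oxopropanoate (racemic) | COC(=O)C(OC)C(=O)c1ccc(OC)cc1 | intermediate
11 | methyl (Z)-2,3-dimethoxy-3-(4-methoxyphenyl)prop-2-enoate | COC(=O)/C(OC)=C(/OC)c1ccc(OC)cc1 | intermediate
12 | N,O-dimethylhydroxylamine hydrochloride | CNOC.Cl | starting material
13 | (Z)-N,2,3-trimethoxy-3-(4-methoxyphenyl)-N-methylprop-2-enamide | CON(C)C(=O)/C(OC)=C(/OC)c1ccc(OC)cc1 | intermediate
14 | [4-(benzyloxy)-2,3,5,6-tetramethoxyphenyl]lithium | COc1c([Li])c(OC)c(OC)c(OCc2ccccc2)c1OC | intermediate
15 | lithium (Z)-1-[4-(benzyloxy)-2,3,5,6-tetramethoxyphenyl]-2,3-dimethoxy-1-[methoxy(methyl)amino]-3-(4-methoxyphenyl)prop-2-en-1-olate (racemic at C1) | COc1c(OC)c(OCc2ccccc2)c(OC)c(OC)c1C(O[Li])(N(C)OC)/C(OC)=C(/OC)c1ccc(OC)cc1 | intermediate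
16 | (Z)-1-[4-(benzyloxy)-2,3,5,6-tetramethoxyphenyl]-2,3-dimethoxy-3-(4-methoxyphenyl)prop-2-en-1-one | COc1c(OC)c(OCc2ccccc2)c(OC)c(OC)c1C(=O)/C(OC)=C(/OC)c1ccc(OC)cc1 | intermediate
17 | iodomagnesium 3-(benzyloxy)-2,4,5-trimethoxy-6-[(Z)-2,3-dimethoxy-3-(4-methoxyphenyl)prop-2-enoyl]phenoxide | COc1c(OC)c(OCc2ccccc2)c(OC)c(O[Mg]I)c1C(=O)/C(OC)=C(/OC)c1ccc(OC)cc1 | intermediate
18 | 7-(benzyloxy)-3,5,6,8-tetramethoxy-2-(4-methoxyphenyl)-4H-chromen-4-one | COc1ccc(-c2oc3c(OC)c(OCc4ccccc4)c(OC)c(OC)c3c(=O)c2OC)cc1 | intermediate
19 | 7-hydroxy-3,5,6,8-tetramethoxy-2-(4-methoxyphenyl)-4H-chromen-4-one | COc1ccc(-c2oc3c(OC)c(O)c(OC)c(OC)c3c(=O)c2OC)cc1 | target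

**Step count and risks**

Total steps: 9. Longest linear sequence: 6 steps (steps 1, 2, 3, 7, 8, 9; the amide branch through steps 4, 5, 6 is equally long).

Steps most likely to fail:

1. Step 7. The hindered aryllithium may fail to add to the amide carbonyl. It may instead act as a base on the N-methoxy group (loss of formaldehyde), or add at the β-carbon with loss of methoxide. Fallback: setting out from amide 13, reduction with i-Bu2AlH (THF, −78 °C) should give (Z)-2,3-dimethoxy-3-(4-methoxyphenyl)prop-2-enal F1. Aryllithium 14, made from bromide 6 as before, should add to this smaller and far more electrophilic carbonyl to give racemic (Z)-1-[4-(benzyloxy)-2,3,5,6-tetramethoxyphenyl]-2,3-dimethoxy-3-(4-methoxyphenyl)prop-2-en-1-ol F2. This acid-sensitive benzylic, allylic alcohol is oxidised at once with MnO2 (CH2Cl2, rt), which returns the route to ketone 16.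

2. Step 8. More than one methyl group may be lost. Once ring C has closed, the C5 methoxy group again sits next to a chelating carbonyl and may be cleaved. Iodide may also remove the methyl group of the β-enol ether first; the resulting 1,3-diketone would still close under the acid treatment, but would use up reagent. Fallback: setting out from ketone 16, the demethylation is driven to completion on purpose (MgI2·OEt2, 3 equiv, toluene, 80 °C; then 1 M HCl, THF). This should give 7-(benzyloxy)-5-hydroxy-3,6,8-trimethoxy-2-(4-methoxyphenyl)-4H-chromen-4-one F3, in which O5 is the only free hydroxyl. Remethylation (Me2SO4, K2CO3, acetone, reflux) comes back to compound 18.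

3. Step 5. The ambident enolate may be methylated on carbon in competition with oxygen. Fallback: setting out from keto ester 10, acid-catalysed ketalisation (HC(OMe)3, cat. TsOH, MeOH, reflux) should give methyl 2,3,3-trimethoxy-3-(4-methoxyphenyl)propanoate F4 (racemic), in which the new methoxy group can only be on oxygen. Heating F4 with cat. TsOH in toluene while methanol is distilled off should eliminate methanol towards the conjugated enol ether and come back to compound 11.

**Further compounds**

F1 | step 7 | (Z)-2,3-dimethoxy-3-(4-methoxyphenyl)prop-2-enal | O=C/C(OC)=C(/OC)c1ccc(OC)cc1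
F2 | step 7 | (Z)-1-[4-(benzyloxy)-2,3,5,6-tetramethoxyphenyl]-2,3-dimethoxy-3-(4-methoxyphenyl)prop-2-en-1-ol (racemic) | COc1c(OC)c(OCc2ccccc2)c(OC)c(OC)c1C(O)/C(OC)=C(/OC)c1ccc(OC)cc1
F3 | step 8 | 7-(benzyloxy)-5-hydroxy-3,6,8-trimethoxy-2-(4-methoxyphenyl)-4H-chromen-4-one | COc1ccc(-c2oc3c(OC)c(OCc4ccccc4)c(OC)c(O)c3c(=O)c2OC)cc1
F4 | step 5 | methyl 2,3,3-trimethoxy-3-(4-methoxyphenyl)propanoate (racemic) | COC(=O)C(OC)C(OC)(OC)c1ccc(OC)cc1
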